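Abbreviations: TBS = tert-butyldimethylsilyl, TBSO = tert-butyldimethylsilyloxy, Bn = benzyl. Isochromanone numbering (C1 lactone carbonyl, O2, C3, C4, C4a, C5–C8, C8a) is used for the target and for the carbons that become it.

## Analysis of the target

The target is a 3,4-dihydroisocoumarin: aromatic ring A is fused to a δ-lactone whose C3 is a lactol carbon bearing a hydroxyl and a CH2O arm. That arm is esterified with 2,4-dihydroxy-3,5,6-trimethylbenzoic acid (ring B), an acid with both ortho positions blocked. Ring A is fully substituted except at C7: methyl at C5, methoxy at C6, a hydrogen-bonded hydroxyl at C8, and the two ring-fusion carbons C4a and C8a. There are two adjacent stereocentres, C3 (R) and C4 (S), with the C3 hydroxyl trans to the C4 methyl. C3 is a ring–chain tautomerisable hemiketal, so its configuration is thermodynamic (hydroxyl axial by the anomeric effect, C4 methyl pseudoaxial to avoid the peri C5 methyl, acyloxymethyl equatorial), and only C4 needs absolute control. The sensitive points are the lactol (in its open keto acid form C4 is benzylic and α to a ketone), the hindered aryl ester next to it, and three free phenols. The difficulty is the crowded C4–C4a–C5 region, the differentiation of the C6 and C8 oxygens, and keeping C4 intact. The strategy rests on the fact that C1–C8a–C8–C7–C6–C5–C4a–C4 carries oxygen on every second carbon (C1, C8, C6, C4a), so it is a poly-β-carbonyl chain that folds into ring A by joining C8a to C4a.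

## Retrosynthetic reasoning

**Lactol C3–O2.** Target 26 is the closed tautomer of keto acid 25. Cutting the C3–O2 bond leaves a ketone at C3 and a carboxylic acid at C1, and the forward closure is spontaneous and sets C3 under thermodynamic control. Keto acid 25 is released from ketone 24, in which the C1 acid is a benzyl ester and the two ring-B phenols are benzyl ethers, so one hydrogenolysis unmasks everything at the end.

**C3 oxidation level.** Ketone 24 is traced back to secondary alcohol 23, and from there to silyl ether 22. C3 is kept at the alcohol level until the penultimate step because a C3 ketone present earlier would make C4 the central carbon of a 1,3-dicarbonyl unit in the polyketone intermediates and destroy its configuration.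

**Ester C–O bond.** Silyl ether 22 is cut at the CH2–O bond into primary alcohol 16 and ring-B acid 21. The acid carbonyl is flanked by two ortho substituents and resists acyl transfer, so the forward step makes the carboxylate the nucleophile and the primary carbon the electrophile. This requires the two side-chain oxygens to be distinguishable. They are therefore carried as two silyl ethers rather than as one cyclic acetal, so that a free vicinal diol never has to be esterified regioselectively. Primary alcohol 16 comes from bis-silyl ether 15.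

**Ring-B acid.** Acid 21 comes from ester 20 by hydrolysis, and ester 20 from 19 by benzylation. The third methyl group of 19 is introduced at the only free ring position of the inexpensive ester 17 through aldehyde 18.

**C6 methyl ether.** Bis-silyl ether 15 comes from resorcylate 14 by methylation of the one phenol that is not hydrogen-bonded to the ester.

**Ring A (C8a–C4a).** Resorcylate 14 is opened at the C8a–C4a bond, through aldol adduct 13, to triketo ester 12. This is the only cut that turns the whole substitution pattern of ring A into a linear chain whose oxygens are already in place. Triketo ester 12 is the adduct of benzyl alcohol 10 with acylketene 11, which is released from diketo-dioxinone 9 by a thermal retro-[4+2] fragmentation. The forward reaction has to favour the aldol closure over other condensations and leave C4 untouched.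

**C4a–C5 bond.** Diketo-dioxinone 9 is cut between the C4a carbonyl and C5 into keto-dioxinone 3 (nucleophile, as its dianion) and Weinreb amide 8 (electrophile). The cut places the only stereochemically relevant carbon (C4) in a small fragment that can be made by auxiliary control.

**C4–C3 bond and C4 stereocentre.** Weinreb amide 8 comes from 7 and aldol adduct 6, and adduct 6 from N-propanoyl oxazolidinone 4 and aldehyde 5 by an auxiliary-controlled syn aldol. This forms the C4–C3 bond, fixes C4 and delivers both oxygens of the side chain in one step. Keto-dioxinone 3 comes from dioxinone 1 and propanoyl chloride 2.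

## Alternatives that were turned down

**Alternative 1:** The lactol is derived from a five-membered carbocycle. The disconnection re-forms a bond between C1 and C3 and leads back to the indanone ketol [(3S)-7-(benzyloxy)-2-hydroxy-5-methoxy-3,4-dimethyl-1-oxo-2,3-dihydro-1H-inden-2-yl]methyl 2,4-bis(benzyloxy)-3,5,6-trimethylbenzoate A2. In the forward key step periodic acid (H5IO6) cleaves the ketol bond of A2, and the liberated acid adds to the new ketone to give the tribenzyl-protected lactol [(3R,4S)-8-(benzyloxy)-3-hydroxy-6-methoxy-4,5-dimethyl-1-oxoisochroman-3-yl]methyl 2,4-bis(benzyloxy)-3,5,6-trimethylbenzoate A1. Hydrogenolysis of the three benzyl ethers of A1 would then finish the synthesis.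
- For: in A1 the lactol oxidation level and the hindered ester are already in place, the cleavage of A2 is mild and chemoselective, and the future C4 is β to the indanone carbonyl and so is not enolisable. On configurational security at C4 this route is stronger than the chosen one.
- Against: A2 presupposes a finished pentasubstituted benzene, an asymmetric method for a benzylic methyl centre next to two ortho substituents, a Friedel–Crafts ring closure beside a benzyl ether, and two successive α-functionalisations to build the quaternary ketol carbon. The hindered acid would have to be attached to a neopentyl-type primary alcohol. The key step itself contributes nothing to the assembly of ring A.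
- Comparison: the chosen route builds ring A, its oxygen pattern and the side-chain carbon skeleton in one operation from acyclic pieces, on going from 9 to 14. In place of the endgame security of A1 it offers a much shorter and more convergent route.

**Alternative 2:** Both benzylic bonds of ring A (C4a–C4 and C8a–C1) are cut at once. In the forward key step CsF releases an aryne from 3,5-dimethoxy-2-methyl-6-(trimethylsilyl)phenyl trifluoromethanesulfonate A4, and dibenzyl malonate A5 inserts across it to give the homophthalate benzyl 2-[2-(benzyloxy)-2-oxoethyl]-4,6-dimethoxy-3-methylbenzoate A3.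
- For: two C–C bonds form in one mild, convergent step from A4 and the cheap diester A5, and the C8 methoxy group polarises the aryne so that the carbon nucleophile should attack C4a as required.
- Against: A4 is a pentasubstituted benzene needing several steps. A5 brings in only C1, C4 and an ester carbon at the C3 position, so A3 lacks the C4 methyl and the CH2O carbon. The two benzyl esters and the two methyl ethers of A3 each have to be differentiated later. The C4 centre would be made by methylating a carbon that is both benzylic and α to a carbonyl, with no inherent control, and it would stay doubly activated through the homologation to the acyloxy ketone.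
- Comparison: it is as convergent as the chosen route, but it leaves the stereochemical problem unsolved. The chosen route sets C4 by an auxiliary-controlled aldol in step 2, before any ring exists.

**Alternative 3:** Ring A is cut at C4a–C5 and C8a–C8. In the forward key step benzyl (4S)-4-[(4R)-2,2-dimethyl-1,3-dioxolan-4-yl]pent-2-ynoate A7 and 1,3-dimethoxy-1-(trimethylsilyloxy)penta-1,3-diene A8 undergo a [4+2] cycloaddition, and elimination of the methoxy group at the former acetal carbon aromatises ring A to give benzyl 2-[(1S)-1-[(4R)-2,2-dimethyl-1,3-dioxolan-4-yl]ethyl]-6-hydroxy-4-methoxy-3-methylbenzoate A6.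
- For: A6 already carries the C6 methyl ether and the free C8 hydroxyl, so no selective methylation is needed, and C4 is only propargylic in A7 and never α to a ketone. On these two points it is as strong as or stronger than the chosen route.
- Against: the C4a–C5 bond must form between the β-carbon of the β-branched ynoate A7 and the methyl-bearing terminus of A8. β-Alkyl ynoates are poor dienophiles, the terminal methyl of A8 disfavours the s-cis diene, and open-chain Michael-type adducts and decomposition of the hydrolytically labile A8 compete. A7 also costs extra steps of alkyne homologation.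
- Comparison: the chosen route forms the equally crowded C8a–C4a bond intramolecularly, in a six-membered aldol driven by aromatisation, from a chain made in one coupling. Because Alternative 3 avoids the polyketone stage altogether, it is kept as the fallback for the key step.

Key step: step 6

Assumptions (remarks on the chemistry): the C3 lactol configuration of the target is taken to be the thermodynamically preferred one and is left to equilibrate in the last step. The configuration of the C3 carbinol carbon in all intermediates is immaterial, because that carbon is oxidised in step 15.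

## Route

Step 1
Reactants: 1 2,2,6-trimethyl-4H-1,3-dioxin-4-one; 2 propanoyl chloride
Product: 3 2,2-dimethyl-6-(2-oxobutyl)-4H-1,3-dioxin-4-one
Conditions: 1 (2.0 equiv), LiN(SiMe3)2 (2.0 equiv), THF, −78 °C; then 2 (1.0 equiv), −78 °C; 1 M HCl
Reagents that add atoms: none
Why: The lithium dienolate of the dioxinone is C-acylated at its exocyclic γ-carbon by the acid chloride (vinylogous Claisen acylation); the second equivalent of dienolate takes up the acidic proton of the product and prevents double acylation.

Step 2
Reactants: 4 (4R)-4-benzyl-3-propanoyl-1,3-oxazolidin-2-one; 5 (tert-butyldimethylsilyloxy)acetaldehyde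
Product: 6 (4R)-4-benzyl-3-[(2R,3R)-4-(TBSO)-3-hydroxy-2-methylbutanoyl]-1,3-oxazolidin-2-one
Conditions: n-Bu2BOTf, Et3N, CH2Cl2, 0 °C; then 5, −78 → 0 °C; pH 7 buffer, MeOH, 30% H2O2, 0 °C
Reagents that add atoms: none
Why: Evans syn-aldol reaction: the Z-boron enolate reacts through a Zimmerman–Traxler chair in which the (R)-benzyl auxiliary shields one enolate face, which fixes the α-methyl centre (the future C4) as 2R and the carbinol as 2,3-syn; the carbinol configuration is erased later.

Step 3
Reactants: 6 (4R)-4-benzyl-3-[(2R,3R)-4-(TBSO)-3-hydroxy-2-methylbutanoyl]-1,3-oxazolidin-2-one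
Product: 7 (2R,3R)-4-(TBSO)-3-hydroxy-N-methoxy-N,2-dimethylbutanamide
Conditions: MeNH(OMe)·HCl, AlMe3, CH2Cl2, −20 → 0 °C; then 0.5 M HCl, 0 °C
Reagents that add atoms: N,O-dimethylhydroxylamine hydrochloride, CNOC.Cl
Why: Aluminium amide transamination of the imide to the Weinreb amide, assisted by the free β-hydroxyl as its aluminium alkoxide; the exocyclic carbonyl is attacked selectively and the α-centre is not enolised.

Step 4
Reactants: 7 (2R,3R)-4-(TBSO)-3-hydroxy-N-methoxy-N,2-dimethylbutanamide
Product: 8 (2R,3R)-3,4-bis(TBSO)-N-methoxy-N,2-dimethylbutanamide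
Conditions: TBSOTf, 2,6-lutidine, CH2Cl2, −78 → 0 °C
Reagents that add atoms: tert-butyldimethylsilyl trifluoromethanesulfonate, CC(C)(C)[Si](C)(C)OS(=O)(=O)C(F)(F)F
Why: Silyl triflate and a hindered base silylate the secondary alcohol cleanly; the silyl ether prevents retro-aldol cleavage and consumption of base in step 5 and is a poor leaving group for β-elimination.

Step 5
Reactants: 3 2,2-dimethyl-6-(2-oxobutyl)-4H-1,3-dioxin-4-one; 8 (2R,3R)-3,4-bis(TBSO)-N-methoxy-N,2-dimethylbutanamide
Product: 9 6-[(5R,6R)-6,7-bis(TBSO)-3,5-dimethyl-2,4-dioxoheptyl]-2,2-dimethyl-4H-1,3-dioxin-4-one (epimer and enol mixture at chain C3)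
Conditions: 3 (1.3 equiv), LiN(i-Pr)2 (2.6 equiv), THF, −78 °C; Et2Zn (1.3 equiv), −78 → −20 °C; then 8 (1.0 equiv), −20 → 0 °C; aq. NH4Cl
Reagents that add atoms: none
Why: Claisen-type C-acylation of the keto-dioxinone dianion at its terminal (ethyl) carbon by the Weinreb amide, forming the C4a–C5 bond. The chelated tetrahedral intermediate survives until the quench, so C4 is never α to a free ketone in strong base, and the zinc enolate is less basic than the lithium dianion, which limits α-deprotonation of 8.

Step 6
Reactants: 9 6-[(5R,6R)-6,7-bis(TBSO)-3,5-dimethyl-2,4-dioxoheptyl]-2,2-dimethyl-4H-1,3-dioxin-4-one; 10 benzyl alcohol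
Product: 14 benzyl 2-[(2S,3R)-3,4-bis(TBSO)butan-2-yl]-4,6-dihydroxy-3-methylbenzoate, via acylketene 11 (not isolated), via triketo ester 12 (not isolated), via aldol adduct 13 (not isolated)
Conditions: 10 (2 equiv), toluene, 110 °C; concentrate; Cs2CO3 (1.5 equiv), i-PrOH/CH2Cl2 (1:1), 0 °C → rt; then AcOH, rt
Reagents that add atoms: none
Why: Heating 9 triggers a retro-[4+2] fragmentation that expels acetone and leaves acylketene 11, which benzyl alcohol (in excess, so that it outruns intramolecular capture by the enol oxygen of the diketone) converts into triketo ester 12. Cs2CO3 then removes the most acidic protons, those at the future C8a, C7 and C5, and the C8a enolate adds to the C4a ketone in a 6-(enolendo)-exo-trig aldol closure that forms the C8a–C4a bond and ring A (adduct 13). Loss of water across C4a–C8a and enolisation of the two remaining ring ketones give the aromatic resorcylate, and the gain in aromaticity makes the sequence irreversible. The closest known reaction type is the thermolysis of diketo-dioxinones in the presence of an alcohol followed by base-mediated aldol aromatisation to resorcylate esters. No stereocentre is created; the existing C4 centre is α only to the C4a ketone, whose other α-position (C5) is doubly activated and ionises first, so the resulting enolate keeps C4–H from ionising and also shuts off E1cB loss of the C3 silyloxy group. The competing Claisen closure (C5 onto the C1 ester) would need a fully substituted nucleophilic carbon and would end in a ring with a quaternary centre that cannot aromatise, so the C5 methyl group itself biases the folding toward the aldol mode. Acidification with AcOH only completes the dehydration and leaves both silyl ethers and the benzyl ester in place.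

Step 7
Reactants: 14 benzyl 2-[(2S,3R)-3,4-bis(TBSO)butan-2-yl]-4,6-dihydroxy-3-methylbenzoate
Product: 15 benzyl 2-[(2S,3R)-3,4-bis(TBSO)butan-2-yl]-6-hydroxy-4-methoxy-3-methylbenzoate
Conditions: MeI (1.1 equiv), K2CO3 (1.2 equiv), acetone, rt
Reagents that add atoms: iodomethane, CI
Why: Williamson methylation of the more acidic, non-chelated hydroxyl para to the ester (the future C6 oxygen); the ortho hydroxyl is held in a hydrogen bond to the ester carbonyl and should stay free with one equivalent of MeI.

Step 8
Reactants: 15 benzyl 2-[(2S,3R)-3,4-bis(TBSO)butan-2-yl]-6-hydroxy-4-methoxy-3-methylbenzoate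
Product: 16 benzyl 2-[(2S,3R)-3-(TBSO)-4-hydroxybutan-2-yl]-6-hydroxy-4-methoxy-3-methylbenzoate
Conditions: HF·pyridine, pyridine, THF, 0 °C
Reagents that add atoms: none
Why: Buffered fluoride desilylation is sterically controlled; the primary silyl ether should be cleaved much faster than the secondary one, which is flanked by the branched benzylic carbon, and the conditions spare the benzyl ester.

Step 9
Reactants: 17 methyl 2,4-dihydroxy-3,6-dimethylbenzoate
Product: 18 methyl 3-formyl-4,6-dihydroxy-2,5-dimethylbenzoate
Conditions: Cl2CHOCH3, TiCl4, CH2Cl2, 0 °C → rt; then ice/1 M HCl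
Reagents that add atoms: dichloromethyl methyl ether, COC(Cl)Cl; water, O
Why: Rieche formylation at the only unsubstituted ring carbon, which is ortho to one hydroxyl and para to the other; hydrolysis of the chloro ether adduct releases the aldehyde.

Step 10
Reactants: 18 methyl 3-formyl-4,6-dihydroxy-2,5-dimethylbenzoate
Product: 19 methyl 2,4-dihydroxy-3,5,6-trimethylbenzoate
Conditions: Et3SiH (3 equiv), CF3CO2H, CH2Cl2, 0 °C → rt
Reagents that add atoms: none
Why: Ionic hydrogenation: the protonated aldehyde takes a hydride, the benzylic alcohol ionises to a cation stabilised by the ortho and para hydroxyls, and a second hydride gives the methyl group; with every ring position occupied, diarylmethane formation is not possible.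

Step 11
Reactants: 19 methyl 2,4-dihydroxy-3,5,6-trimethylbenzoate
Product: 20 methyl 2,4-bis(benzyloxy)-3,5,6-trimethylbenzoate
Conditions: BnBr (2.5 equiv), K2CO3 (3 equiv), DMF, 60 °C
Reagents that add atoms: benzyl bromide, BrCc1ccccc1
Why: Williamson etherification of both phenols; the polar aprotic solvent and heating overcome the flanking methyl groups and the hydrogen bond of the ortho hydroxyl.

Step 12
Reactants: 20 methyl 2,4-bis(benzyloxy)-3,5,6-trimethylbenzoate
Product: 21 2,4-bis(benzyloxy)-3,5,6-trimethylbenzoic acid
Conditions: KOH, DMSO/H2O (4:1), 90 °C; then 1 M HCl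
Reagents that add atoms: potassium hydroxide, [K+].[OH-]
Why: Saponification of a di-ortho-substituted benzoate needs poorly solvated hydroxide at elevated temperature; aryl benzyl ethers are stable to these conditions.

Step 13
Reactants: 16 benzyl 2-[(2S,3R)-3-(TBSO)-4-hydroxybutan-2-yl]-6-hydroxy-4-methoxy-3-methylbenzoate; 21 2,4-bis(benzyloxy)-3,5,6-trimethylbenzoic acid
Product: 22 benzyl 2-[(2S,3R)-4-{[2,4-bis(benzyloxy)-3,5,6-trimethylbenzoyl]oxy}-3-(TBSO)butan-2-yl]-6-hydroxy-4-methoxy-3-methylbenzoate
Conditions: PPh3, diisopropyl azodicarboxylate, THF, 0 °C → rt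
Reagents that add atoms: none
Why: Mitsunobu esterification: the primary alcohol is activated as its alkoxyphosphonium ion and displaced by the carboxylate, so the hindrance around the acid carbonyl does not matter. The carboxylic acid is far more acidic than the chelated phenol and is the only pronucleophile engaged.

Step 14
Reactants: 22 benzyl 2-[(2S,3R)-4-{[2,4-bis(benzyloxy)-3,5,6-trimethylbenzoyl]oxy}-3-(TBSO)butan-2-yl]-6-hydroxy-4-methoxy-3-methylbenzoate
Product: 23 benzyl 2-[(2S,3R)-4-{[2,4-bis(benzyloxy)-3,5,6-trimethylbenzoyl]oxy}-3-hydroxybutan-2-yl]-6-hydroxy-4-methoxy-3-methylbenzoate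
Conditions: HF·pyridine, THF, 0 °C → rt
Reagents that add atoms: none
Why: Acidic fluoride desilylation frees the secondary alcohol without generating an alkoxide, which avoids lactonisation onto the ortho benzyl ester and 1,2-acyl migration of the aryl ester.

Step 15
Reactants: 23 benzyl 2-[(2S,3R)-4-{[2,4-bis(benzyloxy)-3,5,6-trimethylbenzoyl]oxy}-3-hydroxybutan-2-yl]-6-hydroxy-4-methoxy-3-methylbenzoate
Product: 24 benzyl 2-[(2S)-4-{[2,4-bis(benzyloxy)-3,5,6-trimethylbenzoyl]oxy}-3-oxobutan-2-yl]-6-hydroxy-4-methoxy-3-methylbenzoate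
Conditions: Dess–Martin periodinane, NaHCO3, CH2Cl2, 0 °C → rt
Reagents that add atoms: none
Why: Dess–Martin oxidation under buffered, non-basic conditions gives the C3 ketone without enolising the adjacent benzylic C4; the two ortho substituents hold C4–H near the plane of ring A, which further lowers its acidity, and the chelated, ester-deactivated phenol should not be attacked.

Step 16
Reactants: 24 benzyl 2-[(2S)-4-{[2,4-bis(benzyloxy)-3,5,6-trimethylbenzoyl]oxy}-3-oxobutan-2-yl]-6-hydroxy-4-methoxy-3-methylbenzoate
Product: 26 [(3R,4S)-3,8-dihydroxy-6-methoxy-4,5-dimethyl-1-oxo-3,4-dihydro-1H-isochromen-3-yl]methyl 2,4-dihydroxy-3,5,6-trimethylbenzoate (the target), via keto acid 25 (not isolated)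
Conditions: H2 (1 atm), Pd/C, EtOAc, rt
Reagents that add atoms: none
Why: Hydrogenolysis removes the benzyl ester and both benzyl ethers, and the freed C1 acid adds to the C3 ketone (6-exo-trig) to close the lactol. Ring–chain tautomerism lets C3 equilibrate to the epimer with the hydroxyl axial and trans to the pseudoaxial C4 methyl and the acyloxymethyl group equatorial, which is 3R for 4S.

## Compound list

1 | 2,2,6-trimethyl-4H-1,3-dioxin-4-one | CC1=CC(=O)OC(C)(C)O1 | starting material
2 | propanoyl chloride | CCC(Cl)=O | starting material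
3 | 2,2-dimethyl-6-(2-oxobutyl)-4H-1,3-dioxin-4-one | CCC(=O)CC1=CC(=O)OC(C)(C)O1 | intermediate
4 | (4R)-4-benzyl-3-propanoyl-1,3-oxazolidin-2-one | CCC(=O)N1[C@H](Cc2ccccc2)COC1=O | starting material
5 | (tert-butyldimethylsilyloxy)acetaldehyde | O=CCO[Si](C)(C)C(C)(C)C | starting material
6 | (4R)-4-benzyl-3-[(2R,3R)-4-(tert-butyldimethylsilyloxy)-3-hydroxy-2-methylbutanoyl]-1,3-oxazolidin-2-one | O=C1OC[C@@H](Cc2ccccc2)N1C(=O)[C@H](C)[C@@H](O)CO[Si](C)(C)C(C)(C)C | intermediate
7 | (2R,3R)-4-(tert-butyldimethylsilyloxy)-3-hydroxy-N-methoxy-N,2-dimethylbutanamide | CON(C)C(=O)[C@H](C)[C@@H](O)CO[Si](C)(C)C(C)(C)C | intermediate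
8 | (2R,3R)-3,4-bis(tert-butyldimethylsilyloxy)-N-methoxy-N,2-dimethylbutanamide | CON(C)C(=O)[C@H](C)[C@@H](O[Si](C)(C)C(C)(C)C)CO[Si](C)(C)C(C)(C)C | intermediate
9 | 6-[(5R,6R)-6,7-bis(tert-butyldimethylsilyloxy)-3,5-dimethyl-2,4-dioxoheptyl]-2,2-dimethyl-4H-1,3-dioxin-4-one (mixture at chain C3) | CC1(C)OC(=O)C=C(CC(=O)C(C)C(=O)[C@H](C)[C@@H](O[Si](C)(C)C(C)(C)C)CO[Si](C)(C)C(C)(C)C)O1 | intermediate
10 | benzyl alcohol | OCc1ccccc1 | starting material
11 | (8R,9R)-9,10-bis(tert-butyldimethylsilyloxy)-6,8-dimethyldec-1-ene-1,3,5,7-tetrone (acylketene) | O=C=CC(=O)CC(=O)C(C)C(=O)[C@H](C)[C@@H](O[Si](C)(C)C(C)(C)C)CO[Si](C)(C)C(C)(C)C | intermediate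
12 | benzyl (8R,9R)-9,10-bis(tert-butyldimethylsilyloxy)-6,8-dimethyl-3,5,7-trioxodecanoate | O=C(CC(=O)CC(=O)C(C)C(=O)[C@H](C)[C@@H](O[Si](C)(C)C(C)(C)C)CO[Si](C)(C)C(C)(C)C)OCc1ccccc1 | intermediate
13 | benzyl 2-[(2R,3R)-3,4-bis(tert-butyldimethylsilyloxy)butan-2-yl]-2-hydroxy-3-methyl-4,6-dioxocyclohexane-1-carboxylate (ring stereocentres undefined) | CC1C(=O)CC(=O)C(C(=O)OCc2ccccc2)C1(O)[C@H](C)[C@@H](O[Si](C)(C)C(C)(C)C)CO[Si](C)(C)C(C)(C)C | intermediate
14 | benzyl 2-[(2S,3R)-3,4-bis(tert-butyldimethylsilyloxy)butan-2-yl]-4,6-dihydroxy-3-methylbenzoate | Cc1c(O)cc(O)c(C(=O)OCc2ccccc2)c1[C@H](C)[C@@H](O[Si](C)(C)C(C)(C)C)CO[Si](C)(C)C(C)(C)C | intermediate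
15 | benzyl 2-[(2S,3R)-3,4-bis(tert-butyldimethylsilyloxy)butan-2-yl]-6-hydroxy-4-methoxy-3-methylbenzoate | COc1cc(O)c(C(=O)OCc2ccccc2)c(c1C)[C@H](C)[C@@H](O[Si](C)(C)C(C)(C)C)CO[Si](C)(C)C(C)(C)C | intermediate
16 | benzyl 2-[(2S,3R)-3-(tert-butyldimethylsilyloxy)-4-hydroxybutan-2-yl]-6-hydroxy-4-methoxy-3-methylbenzoate | COc1cc(O)c(C(=O)OCc2ccccc2)c(c1C)[C@H](C)[C@@H](O[Si](C)(C)C(C)(C)C)CO | intermediate
17 | methyl 2,4-dihydroxy-3,6-dimethylbenzoate | COC(=O)c1c(C)cc(O)c(C)c1O | starting material
18 | methyl 3-formyl-4,6-dihydroxy-2,5-dimethylbenzoate | COC(=O)c1c(C)c(C=O)c(O)c(C)c1O | intermediate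
19 | methyl 2,4-dihydroxy-3,5,6-trimethylbenzoate | COC(=O)c1c(C)c(C)c(O)c(C)c1O | intermediate
20 | methyl 2,4-bis(benzyloxy)-3,5,6-trimethylbenzoate | COC(=O)c1c(C)c(C)c(OCc2ccccc2)c(C)c1OCc1ccccc1 | intermediate
21 | 2,4-bis(benzyloxy)-3,5,6-trimethylbenzoic acid | OC(=O)c1c(C)c(C)c(OCc2ccccc2)c(C)c1OCc1ccccc1 | intermediate
22 | benzyl 2-[(2S,3R)-4-{[2,4-bis(benzyloxy)-3,5,6-trimethylbenzoyl]oxy}-3-(tert-butyldimethylsilyloxy)butan-2-yl]-6-hydroxy-4-methoxy-3-methylbenzoate | COc1cc(O)c(C(=O)OCc2ccccc2)c(c1C)[C@H](C)[C@@H](O[Si](C)(C)C(C)(C)C)COC(=O)c1c(C)c(C)c(OCc2ccccc2)c(C)c1OCc1ccccc1 | intermediate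
23 | benzyl 2-[(2S,3R)-4-{[2,4-bis(benzyloxy)-3,5,6-trimethylbenzoyl]oxy}-3-hydroxybutan-2-yl]-6-hydroxy-4-methoxy-3-methylbenzoate | COc1cc(O)c(C(=O)OCc2ccccc2)c(c1C)[C@H](C)[C@@H](O)COC(=O)c1c(C)c(C)c(OCc2ccccc2)c(C)c1OCc1ccccc1 | intermediate
24 | benzyl 2-[(2S)-4-{[2,4-bis(benzyloxy)-3,5,6-trimethylbenzoyl]oxy}-3-oxobutan-2-yl]-6-hydroxy-4-methoxy-3-methylbenzoate | COc1cc(O)c(C(=O)OCc2ccccc2)c(c1C)[C@H](C)C(=O)COC(=O)c1c(C)c(C)c(OCc2ccccc2)c(C)c1OCc1ccccc1 | intermediate
25 | 2-[(2S)-4-[(2,4-dihydroxy-3,5,6-trimethylbenzoyl)oxy]-3-oxobutan-2-yl]-6-hydroxy-4-methoxy-3-methylbenzoic acid | COc1cc(O)c(C(=O)O)c(c1C)[C@H](C)C(=O)COC(=O)c1c(C)c(C)c(O)c(C)c1O | intermediate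
26 | [(3R,4S)-3,8-dihydroxy-6-methoxy-4,5-dimethyl-1-oxo-3,4-dihydro-1H-isochromen-3-yl]methyl 2,4-dihydroxy-3,5,6-trimethylbenzoate | COc1cc(O)c2c(c1C)[C@H](C)[C@](O)(COC(=O)c1c(C)c(C)c(O)c(C)c1O)OC2=O | target

## Step count and least certain steps

Total: 16 steps. Longest linear sequence: 11 steps (steps 2–8 and 13–16, from oxazolidinone 4). The dioxinone branch is one step (step 1) and the ring-B branch four steps (steps 9–12).

**Step 6 (key step).** The C4a ketone is flanked by two branched carbons, so the aldol closure may be slow. In that case the acylketene or the triketo ester can be diverted into O-cyclisation to pyranones or into retro-Claisen cleavage by the alkoxide. Prolonged heating of the 1,3-diketone can also let enolisation reach C4 and erode its configuration. Fallback, a cycloaddition that avoids the polyketone stage: setting out from Weinreb amide 8, reduction with i-Bu2AlH (THF, −78 °C) gives (2R,3R)-3,4-bis(TBSO)-2-methylbutanal F1. Homologation with dimethyl (1-diazo-2-oxopropyl)phosphonate and K2CO3 in MeOH gives (3S,4R)-4,5-bis(TBSO)-3-methylpent-1-yne F2. Deprotonation with n-BuLi and acylation with benzyl chloroformate gives benzyl (4S,5R)-5,6-bis(TBSO)-4-methylhex-2-ynoate F3. Heating F3 with 1,3-dimethoxy-1-(trimethylsilyloxy)penta-1,3-diene F4 in toluene, followed by a mild acidic work-up, should give the [4+2] adduct, which loses methanol and the trimethylsilyl group to arrive directly at 15. The route is rejoined at 15, and steps 5, 6 and 7 are bypassed.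

**Step 5.** Addition of the secondary carbon of the dianion to an α-branched Weinreb amide is sterically demanding. Proton transfer from 8 to the dianion may then compete, returning both partners and partly epimerising the amide. Fallback, aldol addition and oxidation in place of acylation: from 8, the aldehyde (2R,3R)-3,4-bis(TBSO)-2-methylbutanal F1 (reduction as above) is added at −78 °C to the dianion of 3. This gives 6-[(5S,6R)-6,7-bis(TBSO)-4-hydroxy-3,5-dimethyl-2-oxoheptyl]-2,2-dimethyl-4H-1,3-dioxin-4-one F5 as a mixture of carbinol epimers. Dess–Martin oxidation of F5 returns to 9.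

**Step 8.** Discrimination between the two silyl ethers may be incomplete, or the secondary silyl group may migrate to the freed primary oxygen. Either would give mixtures of regioisomeric alcohols. Fallback that needs no differentiation of the silyl groups: from 15, excess HF·pyridine at rt gives the diol benzyl 2-[(2S,3R)-3,4-dihydroxybutan-2-yl]-6-hydroxy-4-methoxy-3-methylbenzoate F6. Tosyl chloride, Et3N and catalytic Bu2SnO sulfonylate the primary hydroxyl to give benzyl 2-[(2S,3R)-3-hydroxy-4-(tosyloxy)butan-2-yl]-6-hydroxy-4-methoxy-3-methylbenzoate F7. The cesium salt of 21 (from 21 and Cs2CO3, DMF, 50 °C) displaces the tosylate, directly or through the terminal epoxide, at the primary carbon. This returns to 23, and steps 13 and 14 are skipped.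

**Step 12.** Attack of hydroxide on the doubly flanked ester carbonyl may be too slow, and harsher conditions risk cleavage of the benzyl ethers. Fallback by a redox detour: from 20, LiAlH4 in THF gives [2,4-bis(benzyloxy)-3,5,6-trimethylphenyl]methanol F8. MnO2 in CH2Cl2 gives 2,4-bis(benzyloxy)-3,5,6-trimethylbenzaldehyde F9. Pinnick oxidation (NaClO2, NaH2PO4, 2-methylbut-2-ene, t-BuOH/H2O) returns to 21.

**Step 15.** The oxidant may attack the electron-rich ring A through its free phenol, or the new ketone may enolise toward the benzylic C4 and lose configuration. Fallback that masks the phenol first: from 23, BnBr and K2CO3 in acetone give benzyl 6-(benzyloxy)-2-[(2S,3R)-4-{[2,4-bis(benzyloxy)-3,5,6-trimethylbenzoyl]oxy}-3-hydroxybutan-2-yl]-4-methoxy-3-methylbenzoate F10. Dess–Martin oxidation gives benzyl 6-(benzyloxy)-2-[(2S)-4-{[2,4-bis(benzyloxy)-3,5,6-trimethylbenzoyl]oxy}-3-oxobutan-2-yl]-4-methoxy-3-methylbenzoate F11. Hydrogenolysis over Pd/C removes all four benzyl groups and returns to 26 through 25.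

## Further compounds

F1 | step 6 | (2R,3R)-3,4-bis(tert-butyldimethylsilyloxy)-2-methylbutanal | O=C[C@H](C)[C@@H](O[Si](C)(C)C(C)(C)C)CO[Si](C)(C)C(C)(C)C
F2 | step 6 | (3S,4R)-4,5-bis(tert-butyldimethylsilyloxy)-3-methylpent-1-yne | C#C[C@H](C)[C@@H](O[Si](C)(C)C(C)(C)C)CO[Si](C)(C)C(C)(C)C
F3 | step 6 | benzyl (4S,5R)-5,6-bis(tert-butyldimethylsilyloxy)-4-methylhex-2-ynoate | O=C(OCc1ccccc1)C#C[C@H](C)[C@@H](O[Si](C)(C)C(C)(C)C)CO[Si](C)(C)C(C)(C)C
F4 | step 6 | 1,3-dimethoxy-1-(trimethylsilyloxy)penta-1,3-diene | CC=C(OC)C=C(OC)O[Si](C)(C)C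
F5 | step 5 | 6-[(5S,6R)-6,7-bis(tert-butyldimethylsilyloxy)-4-hydroxy-3,5-dimethyl-2-oxoheptyl]-2,2-dimethyl-4H-1,3-dioxin-4-one (mixture at chain C3 and C4) | CC1(C)OC(=O)C=C(CC(=O)C(C)C(O)[C@H](C)[C@@H](O[Si](C)(C)C(C)(C)C)CO[Si](C)(C)C(C)(C)C)O1
F6 | step 8 | benzyl 2-[(2S,3R)-3,4-dihydroxybutan-2-yl]-6-hydroxy-4-methoxy-3-methylbenzoate | COc1cc(O)c(C(=O)OCc2ccccc2)c(c1C)[C@H](C)[C@@H](O)CO
F7 | step 8 | benzyl 2-[(2S,3R)-3-hydroxy-4-(4-methylbenzenesulfonyloxy)butan-2-yl]-6-hydroxy-4-methoxy-3-methylbenzoate | COc1cc(O)c(C(=O)OCc2ccccc2)c(c1C)[C@H](C)[C@@H](O)COS(=O)(=O)c1ccc(C)cc1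
F8 | step 12 | [2,4-bis(benzyloxy)-3,5,6-trimethylphenyl]methanol | OCc1c(C)c(C)c(OCc2ccccc2)c(C)c1OCc1ccccc1
F9 | step 12 | 2,4-bis(benzyloxy)-3,5,6-trimethylbenzaldehyde | O=Cc1c(C)c(C)c(OCc2ccccc2)c(C)c1OCc1ccccc1
F10 | step 15 | benzyl 6-(benzyloxy)-2-[(2S,3R)-4-{[2,4-bis(benzyloxy)-3,5,6-trimethylbenzoyl]oxy}-3-hydroxybutan-2-yl]-4-methoxy-3-methylbenzoate | COc1cc(OCc2ccccc2)c(C(=O)OCc2ccccc2)c(c1C)[C@H](C)[C@@H](O)COC(=O)c1c(C)c(C)c(OCc2ccccc2)c(C)c1OCc1ccccc1
F11 | step 15 | benzyl 6-(benzyloxy)-2-[(2S)-4-{[2,4-bis(benzyloxy)-3,5,6-trimethylbenzoyl]oxy}-3-oxobutan-2-yl]-4-methoxy-3-methylbenzoate | COc1cc(OCc2ccccc2)c(C(=O)OCc2ccccc2)c(c1C)[C@H](C)C(=O)COC(=O)c1c(C)c(C)c(OCc2ccccc2)c(C)c1OCc1ccccc1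
A1 | alternative 1 | [(3R,4S)-8-(benzyloxy)-3-hydroxy-6-methoxy-4,5-dimethyl-1-oxoisochroman-3-yl]methyl 2,4-bis(benzyloxy)-3,5,6-trimethylbenzoate | COc1cc(OCc2ccccc2)c2c(c1C)[C@H](C)[C@](O)(COC(=O)c1c(C)c(C)c(OCc3ccccc3)c(C)c1OCc1ccccc1)OC2=O
A2 | alternative 1 | [(3S)-7-(benzyloxy)-2-hydroxy-5-methoxy-3,4-dimethyl-1-oxo-2,3-dihydro-1H-inden-2-yl]methyl 2,4-bis(benzyloxy)-3,5,6-trimethylbenzoate (either C2 epimer) | COc1cc(OCc2ccccc2)c2c(c1C)[C@H](C)C(O)(COC(=O)c1c(C)c(C)c(OCc3ccccc3)c(C)c1OCc1ccccc1)C2=O
A3 | alternative 2 | benzyl 2-[2-(benzyloxy)-2-oxoethyl]-4,6-dimethoxy-3-methylbenzoate | COc1cc(OC)c(C(=O)OCc2ccccc2)c(CC(=O)OCc2ccccc2)c1C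
A4 | alternative 2 | 3,5-dimethoxy-2-methyl-6-(trimethylsilyl)phenyl trifluoromethanesulfonate | COc1cc(OC)c([Si](C)(C)C)c(OS(=O)(=O)C(F)(F)F)c1C
A5 | alternative 2 | dibenzyl malonate | O=C(CC(=O)OCc1ccccc1)OCc1ccccc1
A6 | alternative 3 | benzyl 2-[(1S)-1-[(4R)-2,2-dimethyl-1,3-dioxolan-4-yl]ethyl]-6-hydroxy-4-methoxy-3-methylbenzoate | COc1cc(O)c(C(=O)OCc2ccccc2)c(c1C)[C@H](C)[C@@H]1COC(C)(C)O1
A7 | alternative 3 | benzyl (4S)-4-[(4R)-2,2-dimethyl-1,3-dioxolan-4-yl]pent-2-ynoate | O=C(OCc1ccccc1)C#C[C@H](C)[C@@H]1COC(C)(C)O1
A8 | alternative 3 | 1,3-dimethoxy-1-(trimethylsilyloxy)penta-1,3-diene | CC=C(OC)C=C(OC)O[Si](C)(C)C
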